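**Plan**

The chain is numbered from the ester carbonyl (C1) to the brominated carbon (C20). The feature that allows the key step is the 2,5-trans oxolane made of C5, C6, C7, C8 and the ring oxygen: it splits into a two-atom unit (C8 and the ring oxygen, an aldehyde) and a three-carbon unit (C5–C6–C7, an allylsilane with silicon on C5), and C6 is unsubstituted, so the silicon left there can be removed afterwards.
Retrosynthesis cuts C19=C20 (bromo-Wittig), then C10–C11 (Sonogashira), then C9≡C10 (alkyne homologation of a C9 aldehyde), then the ring bonds C7–C8 and O–C5 together, and last the C5–Si bond and the C5=C6 alkene of an allylic chloride.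
Forward: cross-metathesis and copper-catalysed allylic silylation give the allylsilane; its (3+2) annulation with chelated benzyloxyacetaldehyde closes the only ring; silicon is removed from C6, the C9 arm becomes an alkyne, an iododienal made from hept-6-yn-1-ol is coupled on, and the bromoalkene is installed last.
Stereochemistry: the allylsilane centre comes from the chiral copper catalyst and is relayed to C5 with inversion in the annulation; C8 comes from the chelate-controlled topicity of the same step; the two E alkenes come from syn hydrozirconation and a stabilised ylide, the Z bromoalkene from a non-stabilised ylide.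

Key step: step 3

Assumption: in step 2 the enantiomer of the chiral carbene ligand is the one that gives the S allylsilane; the sense of induction is to be confirmed on the first batch before material is carried on.

**Route**

Step 1
Reactants: 1 methyl hex-5-enoate; 2 (2Z)-1,4-dichlorobut-2-ene
Product: 3 methyl (5E)-7-chlorohept-5-enoate
Conditions: 2 (3 equiv), second-generation Grubbs catalyst RuCl2(=CHPh)(H2IMes)(PCy3) (2 mol%), CH2Cl2, 40 °C
Reagents that add atoms: none
Why: Olefin cross-metathesis of the terminal alkene with an excess of the symmetrical internal dichloride exchanges the terminal methylidene for a 2-chloroethylidene unit and, being reversible, should settle mainly on the E allylic chloride (any Z isomer is removed before step 2, because alkene geometry feeds into the enantioselectivity there).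

Step 2
Reactants: 3 methyl (5E)-7-chlorohept-5-enoate
Product: 4 methyl (5S)-5-[dimethyl(phenyl)silyl]hept-6-enoate
Conditions: PhMe2Si–Bpin (1.5 equiv), CuCl (5 mol%), chiral N-heterocyclic carbene precursor (azolium salt, 5.5 mol%), NaOMe (1.5 equiv), CH2Cl2, 0 °C
Reagents that add atoms: 2-[dimethyl(phenyl)silyl]-4,4,5,5-tetramethyl-1,3,2-dioxaborolane, CC1(C)OB(OC1(C)C)[Si](C)(C)c1ccccc1
Why: Copper-catalysed enantioselective allylic substitution with a silicon–boron reagent, in which methoxide activates the Si–B bond, the chiral carbene–copper silyl species delivers silicon to C5 in an SN2′ sense with loss of chloride from C7, the ligand enantiomer fixes the S configuration at C5, and the methyl ester is indifferent to NaOMe.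

Step 3
Reactants: 4 methyl (5S)-5-[dimethyl(phenyl)silyl]hept-6-enoate; 5 benzyloxyacetaldehyde
Product: 6 methyl 4-[(2R,3S,5S)-5-[(benzyloxy)methyl]-3-[dimethyl(phenyl)silyl]oxolan-2-yl]butanoate
Conditions: 5 (1.5 equiv) and SnCl4 (1.5 equiv) premixed, 4 Å molecular sieves, CH2Cl2, −78 °C; then 4, −78 → −45 °C; aq. NaHCO3
Reagents that add atoms: none
Why: SnCl4 ties the carbonyl oxygen and the benzyloxy oxygen of 5 into a five-membered chelate, and the terminal alkene carbon C7 of 4 adds to the activated carbonyl (C7–C8) on the alkene face opposite to the C5–Si bond, with the C5 hydrogen eclipsing the double bond; the positive charge that develops at C6 is bridged by silicon, silicon settles on C6, and the tin-bound alkoxide attacks C5 from the side opposite to silicon (O–C5). The closest known reaction type is the Lewis acid-promoted (3+2) annulation of α-substituted dimethyl(phenyl)silyl allylsilanes with aldehydes, in which SnCl4-chelated α-alkoxy aldehydes give 2,5-trans oxolanes; 4 differs from the closest examples only in carrying a plain alkyl chain instead of a β-silyloxy group on the silicon-bearing carbon. The oxolane closes by attack of oxygen on C5 of the silicon-bridged cation with the breaking C5–Si bond outside the new ring, a 5-exo-tet closure in that sense (in the language used for epoxide openings it would be called 5-endo, because both carbons of the three-membered ring end up in the oxolane), and it inverts C5. C5 (R) is therefore set by the S centre of 4 through anti attack followed by inversion, C6 (silicon trans to the C5 chain) by the trans geometry of the bridged cation and its anti opening, and C8 (S) by the topicity of the C–C bond formation, the chelate reacting through an antiperiplanar arrangement in which the aldehyde hydrogen, not the tin-bearing arm, lies over the crowded C5 side. The step needs ring closure to outrun loss of silicon to chloride (plain allylation), which the low temperature, the phenyl-bearing silyl group and the five-ring closure should secure, and it needs 2,5-trans over 2,5-cis selectivity, which rests on the α-benzyloxy group that makes the chelate possible; the chelate is preformed with an excess of SnCl4 so that the ester of 4 does not compete for the Lewis acid.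

Step 4
Reactants: 6 methyl 4-[(2R,3S,5S)-5-[(benzyloxy)methyl]-3-[dimethyl(phenyl)silyl]oxolan-2-yl]butanoate
Product: 8 methyl 4-[(2R,3S,5S)-5-[(benzyloxy)methyl]-3-hydroxyoxolan-2-yl]butanoate, via acetoxysilane 7 (not isolated)
Conditions: Hg(OAc)2 (1.5 equiv), AcOOH (32% in AcOH, excess), AcOH, rt
Reagents that add atoms: peracetic acid, CC(=O)OO
Why: Tamao–Fleming oxidation in its one-pot form, in which mercuridesilylation takes the phenyl group off silicon and the peracid then moves C6 from silicon to oxygen with retention, under acetate-buffered conditions that the methyl ester, the benzyl ether and the oxolane should tolerate.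

Step 5
Reactants: 8 methyl 4-[(2R,3S,5S)-5-[(benzyloxy)methyl]-3-hydroxyoxolan-2-yl]butanoate
Product: 9 O-[(2R,3S,5S)-5-[(benzyloxy)methyl]-2-(4-methoxy-4-oxobutyl)oxolan-3-yl] 1H-imidazole-1-carbothioate
Conditions: 1,1′-thiocarbonyldiimidazole (1.5 equiv), DMAP (0.2 equiv), ClCH2CH2Cl, 70 °C
Reagents that add atoms: 1,1′-thiocarbonyldiimidazole, S=C(n1ccnc1)n1ccnc1
Why: Thioacylation of the only free hydroxyl group gives the thiocarbonyl derivative required for a Barton–McCombie deoxygenation without touching the ester or the benzyl ether.

Step 6
Reactants: 9 O-[(2R,3S,5S)-5-[(benzyloxy)methyl]-2-(4-methoxy-4-oxobutyl)oxolan-3-yl] 1H-imidazole-1-carbothioate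
Product: 10 methyl 4-[(2R,5S)-5-[(benzyloxy)methyl]oxolan-2-yl]butanoate
Conditions: Bu3SnH (1.5 equiv), AIBN (0.1 equiv), toluene, 110 °C; KF work-up
Reagents that add atoms: none
Why: Barton–McCombie deoxygenation, in which the stannyl radical adds to sulfur, the C6–O bond breaks to a secondary ring radical and this takes hydrogen from Bu3SnH, so that C6 becomes a methylene group while C5 and C8 are not involved.

Step 7
Reactants: 10 methyl 4-[(2R,5S)-5-[(benzyloxy)methyl]oxolan-2-yl]butanoate
Product: 11 methyl 4-[(2R,5S)-5-(hydroxymethyl)oxolan-2-yl]butanoate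
Conditions: H2 (1 atm), 10% Pd/C, EtOAc, rt
Reagents that add atoms: none
Why: Catalytic hydrogenolysis of the benzyl ether over palladium on carbon frees the primary alcohol at C9 and leaves the ester and the oxolane untouched.

Step 8
Reactants: 11 methyl 4-[(2R,5S)-5-(hydroxymethyl)oxolan-2-yl]butanoate
Product: 12 methyl 4-[(2R,5S)-5-formyloxolan-2-yl]butanoate
Conditions: TEMPO (0.1 equiv), PhI(OAc)2 (1.1 equiv), CH2Cl2, rt; used crude
Reagents that add atoms: none
Why: The TEMPO-catalysed oxidation with PhI(OAc)2 as terminal oxidant stops at the aldehyde and is free of base, so the α-oxygenated centre C8 should keep its configuration.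

Step 9
Reactants: 12 methyl 4-[(2R,5S)-5-formyloxolan-2-yl]butanoate
Product: 13 methyl 4-[(2R,5S)-5-ethynyloxolan-2-yl]butanoate
Conditions: dimethyl (1-diazo-2-oxopropyl)phosphonate (1.3 equiv), K2CO3 (2 equiv), MeOH, 0 °C → rt
Reagents that add atoms: dimethyl (1-diazo-2-oxopropyl)phosphonate, COP(=O)(OC)C(=[N+]=[N-])C(C)=O
Why: Ohira–Bestmann homologation (the Seyferth–Gilbert reaction run with deacylation in the flask), in which the diazomethylphosphonate anion adds to the aldehyde, the alkylidene carbene formed after loss of phosphate and N2 undergoes a 1,2-hydrogen shift to the terminal alkyne, carbonate in methanol cannot change the methyl ester, and the low temperature should limit epimerisation at C8.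

Step 10
Reactants: 14 hept-6-yn-1-ol
Product: 16 (6E)-7-iodohept-6-en-1-ol, via alkenylzirconocene chloride 15 (not isolated)
Conditions: Cp2Zr(H)Cl (2.2 equiv), THF, rt; then I2 (1.1 equiv), 0 °C
Reagents that add atoms: iodine, II
Why: Hydrozirconation–iodination, in which the first equivalent of Cp2Zr(H)Cl is taken up by the hydroxyl group, the second adds syn across the terminal alkyne with zirconium on the terminal carbon, and iodine cleaves the C–Zr bond with retention to give the E iodoalkene.

Step 11
Reactants: 16 (6E)-7-iodohept-6-en-1-ol
Product: 17 (6E)-7-iodohept-6-enal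
Conditions: TEMPO (0.1 equiv), PhI(OAc)2 (1.1 equiv), CH2Cl2, rt
Reagents that add atoms: none
Why: TEMPO-catalysed oxidation of the primary alcohol stops at the aldehyde and leaves the iodoalkene alone.

Step 12
Reactants: 17 (6E)-7-iodohept-6-enal
Product: 18 (2E,8E)-9-iodonona-2,8-dienal
Conditions: Ph3P=CHCHO (1.2 equiv), toluene, 80 °C
Reagents that add atoms: (triphenylphosphoranylidene)acetaldehyde, O=CC=P(c1ccccc1)(c1ccccc1)c1ccccc1
Why: Wittig reaction with the stabilised formylmethylene ylide should give the E enal, and a small excess of ylide at moderate temperature keeps a second homologation of the less electrophilic enal in check.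

Step 13
Reactants: 13 methyl 4-[(2R,5S)-5-ethynyloxolan-2-yl]butanoate; 18 (2E,8E)-9-iodonona-2,8-dienal
Product: 19 methyl 4-[(2R,5S)-5-[(3E,9E)-11-oxoundeca-3,9-dien-1-yn-1-yl]oxolan-2-yl]butanoate
Conditions: Pd(PPh3)4 (5 mol%), CuI (10 mol%), Et3N (3 equiv), degassed THF, rt, dark
Reagents that add atoms: none
Why: Sonogashira coupling, in which zerovalent palladium inserts into the C–I bond with retention of the E geometry and the copper acetylide of 13 transfers the alkynyl group, forms the C10–C11 bond under conditions (tertiary amine, room temperature) that the enal and the C8 centre should survive.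

Step 14
Reactants: 19 methyl 4-[(2R,5S)-5-[(3E,9E)-11-oxoundeca-3,9-dien-1-yn-1-yl]oxolan-2-yl]butanoate
Product: 20 methyl 4-[(2R,5S)-5-[(3E,9E,11Z)-12-bromododeca-3,9,11-trien-1-yn-1-yl]oxolan-2-yl]butanoate
Conditions: BrCH2PPh3Br (1.5 equiv), KOtBu (1.4 equiv), THF, −78 °C; then 19, −78 → −20 °C, dark
Reagents that add atoms: (bromomethyl)triphenylphosphonium bromide, BrC[P+](c1ccccc1)(c1ccccc1)c1ccccc1.[Br-]
Why: Wittig reaction of the enal with the non-stabilised bromomethylene ylide under kinetic control at low temperature should give the Z bromoalkene, the aldehyde being far more reactive than the methyl ester toward the ylide.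

**Compound list**

1 | methyl hex-5-enoate | C=CCCCC(=O)OC | starting material
2 | (2Z)-1,4-dichlorobut-2-ene | ClC/C=C\CCl | starting material
3 | methyl (5E)-7-chlorohept-5-enoate | COC(=O)CCC/C=C/CCl | intermediate
4 | methyl (5S)-5-[dimethyl(phenyl)silyl]hept-6-enoate | COC(=O)CCC[C@H]([Si](C)(C)c1ccccc1)C=C | intermediate
5 | benzyloxyacetaldehyde | O=CCOCc1ccccc1 | starting material
6 | methyl 4-[(2R,3S,5S)-5-[(benzyloxy)methyl]-3-[dimethyl(phenyl)silyl]oxolan-2-yl]butanoate | COC(=O)CCC[C@@H]1[C@@H]([Si](C)(C)c2ccccc2)C[C@@H](COCc2ccccc2)O1 | intermediate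
7 | methyl 4-[(2R,3S,5S)-3-[(acetyloxy)dimethylsilyl]-5-[(benzyloxy)methyl]oxolan-2-yl]butanoate | COC(=O)CCC[C@@H]1[C@@H]([Si](C)(C)OC(C)=O)C[C@@H](COCc2ccccc2)O1 | intermediate
8 | methyl 4-[(2R,3S,5S)-5-[(benzyloxy)methyl]-3-hydroxyoxolan-2-yl]butanoate | COC(=O)CCC[C@@H]1[C@@H](O)C[C@@H](COCc2ccccc2)O1 | intermediate
9 | O-[(2R,3S,5S)-5-[(benzyloxy)methyl]-2-(4-methoxy-4-oxobutyl)oxolan-3-yl] 1H-imidazole-1-carbothioate | COC(=O)CCC[C@@H]1[C@@H](OC(=S)n2ccnc2)C[C@@H](COCc2ccccc2)O1 | intermediate
10 | methyl 4-[(2R,5S)-5-[(benzyloxy)methyl]oxolan-2-yl]butanoate | COC(=O)CCC[C@@H]1CC[C@@H](COCc2ccccc2)O1 | intermediate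
11 | methyl 4-[(2R,5S)-5-(hydroxymethyl)oxolan-2-yl]butanoate | COC(=O)CCC[C@@H]1CC[C@@H](CO)O1 | intermediate
12 | methyl 4-[(2R,5S)-5-formyloxolan-2-yl]butanoate | COC(=O)CCC[C@@H]1CC[C@@H](C=O)O1 | intermediate
13 | methyl 4-[(2R,5S)-5-ethynyloxolan-2-yl]butanoate | COC(=O)CCC[C@@H]1CC[C@@H](C#C)O1 | intermediate
14 | hept-6-yn-1-ol | OCCCCCC#C | starting material
15 | chlorobis(cyclopentadienyl)[(1E)-7-{[chlorobis(cyclopentadienyl)zirconio]oxy}hept-1-en-1-yl]zirconium | Cl[Zr](C1C=CC=C1)(C1C=CC=C1)/C=C/CCCCCO[Zr](Cl)(C1C=CC=C1)C1C=CC=C1 | intermediate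
16 | (6E)-7-iodohept-6-en-1-ol | OCCCCC/C=C/I | intermediate
17 | (6E)-7-iodohept-6-enal | O=CCCCC/C=C/I | intermediate
18 | (2E,8E)-9-iodonona-2,8-dienal | O=C/C=C/CCCC/C=C/I | intermediate
19 | methyl 4-[(2R,5S)-5-[(3E,9E)-11-oxoundeca-3,9-dien-1-yn-1-yl]oxolan-2-yl]butanoate | COC(=O)CCC[C@@H]1CC[C@@H](C#C/C=C/CCCC/C=C/C=O)O1 | intermediate
20 | methyl 4-[(2R,5S)-5-[(3E,9E,11Z)-12-bromododeca-3,9,11-trien-1-yn-1-yl]oxolan-2-yl]butanoate | COC(=O)CCC[C@@H]1CC[C@@H](C#C/C=C/CCCC/C=C/C=C\Br)O1 | target

**Count and risks**

Total step count: 14. Longest linear sequence: 11 steps (steps 1–9, 13 and 14); the three-step iododienal branch (steps 10–12) joins at step 13.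

Steps most likely to fail:

1. Step 3. Chloride may take silicon off the β-silyl cation before the oxygen closes, so that plain allylation competes with annulation; the remote ester carbonyl may capture the cation; and weak chelation would erode the 2,5-trans selectivity. The fallback sets out from 4 and 5 and forms the same two ring bonds in two operations. The addition is run deliberately in the allylation mode (TiCl4, CH2Cl2, −78 °C), where anti SE′ attack through the same chelated arrangement should give the homoallylic alcohol methyl (5E,8S)-9-(benzyloxy)-8-hydroxynon-5-enoate F1. Iodoetherification (I2, NaHCO3, MeCN, 0 °C), a 5-endo cyclisation that is reported to turn E homoallylic alcohols into 2,5-trans 3-iodooxolanes, should then give methyl 4-[(2R,3S,5S)-5-[(benzyloxy)methyl]-3-iodooxolan-2-yl]butanoate F2. Radical deiodination (Bu3SnH, AIBN, toluene, 80 °C) brings the material back to the route at 10.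

2. Step 4. The ring oxygen is β to silicon, so acid- or mercury-promoted β-elimination across C5–C6 may open the oxolane, and removal of the phenyl group from the hindered ring silane may stall. The fallback sets out from 6 and removes silicon without an alcohol stage, by fluoride-promoted protiodesilylation (TBAF, wet DMF, 85 °C). This reaction is known for dimethyl(phenyl)silyl groups on oxolanes of this origin and cleaves first the phenyl–silicon and then the C6–Si bond. The hot wet fluoride is expected to saponify the methyl ester as well, so the product is taken as 4-[(2R,5S)-5-[(benzyloxy)methyl]oxolan-2-yl]butanoic acid F3 and re-esterified (TMSCHN2, MeOH/toluene, 0 °C). It comes back to the route at 10 and bypasses steps 4–6.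

3. Step 14. Z selectivity of the bromo-Wittig reaction may be insufficient, and the light-sensitive (1Z,3E)-bromodiene may isomerise, with geometric isomers that are hard to separate at the last stage. The fallback sets out from 19. Corey–Fuchs dibromo-olefination (CBr4, PPh3, CH2Cl2, 0 °C) should give methyl 4-[(2R,5S)-5-[(3E,9E)-12,12-dibromododeca-3,9,11-trien-1-yn-1-yl]oxolan-2-yl]butanoate F4. Palladium-catalysed hydrogenolysis (Pd(PPh3)4, Bu3SnH, toluene, rt) then removes selectively the more accessible bromine trans to the chain, a known way to (1Z,3E)-1-bromodienes. It comes back to the route at 20.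

Further compounds
F1 | step 3 | methyl (5E,8S)-9-(benzyloxy)-8-hydroxynon-5-enoate | COC(=O)CCC/C=C/C[C@@H](COCc1ccccc1)O
F2 | step 3 | methyl 4-[(2R,3S,5S)-5-[(benzyloxy)methyl]-3-iodooxolan-2-yl]butanoate | COC(=O)CCC[C@@H]1[C@@H](I)C[C@@H](COCc2ccccc2)O1
F3 | step 4 | 4-[(2R,5S)-5-[(benzyloxy)methyl]oxolan-2-yl]butanoic acid | OC(=O)CCC[C@@H]1CC[C@@H](COCc2ccccc2)O1
F4 | step 14 | methyl 4-[(2R,5S)-5-[(3E,9E)-12,12-dibromododeca-3,9,11-trien-1-yn-1-yl]oxolan-2-yl]butanoate | COC(=O)CCC[C@@H]1CC[C@@H](C#C/C=C/CCCC/C=C/C=C(Br)Br)O1
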